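**Assumption:** Artelasticin has no stereocentres and no E/Z-defined alkenes (all three olefins end in CMe2), so the "single enantiomer" requirement is moot and no stereocontrol is needed.

## Retrosynthetic overview

1. Target 10 ⇐ one-pot triple olefin cross-metathesis with 2-methyl-2-butene on the unprotected 3,6,8-triallyl tetrahydroxyflavone 8, so all three prenyl groups are made in the last step.
2. 8 ⇐ O-demethylation of 7; 7 ⇐ double aromatic Claisen rearrangement of the 5,7-bis(allyl ether) 6, which converges on the 6,8-diallyl pattern.
3. 6 ⇐ bis-O-allylation of 3-allyl-5,7-dihydroxyflavone 5.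
4. 5 ⇐ thermal Mentzer [3+3] pyrone annulation of phloroglucinol with the α-allyl aroylacetate 3, which forms C4–C4a and O1–C2 in one step with the C3 substituent already in place (no Baker–Venkataraman or chalcone intermediate).
5. Ring order: rings A and B are purchased; only ring C (the pyranone) is built, in step 2.

## Route

**Step 1**
Reactants: 1, ethyl 3-(2,4-dimethoxyphenyl)-3-oxopropanoate; 2, allyl bromide
Product: 3, ethyl 2-(2,4-dimethoxybenzoyl)pent-4-enoate (racemic; this centre is lost in step 2)
Conditions: K2CO3 (1.5 equiv), allyl bromide (1.05 equiv), acetone, reflux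
Reagents that add atoms: allyl bromide, C=CCBr
Why: C-alkylation of a stabilised β-ketoester enolate (acetoacetic-ester-type alkylation); near-stoichiometric halide limits dialkylation.

**Step 2**
Reactants: 3, ethyl 2-(2,4-dimethoxybenzoyl)pent-4-enoate (2 equiv); 4, phloroglucinol (anhydrous)
Product: 5, 3-allyl-2-(2,4-dimethoxyphenyl)-5,7-dihydroxy-4H-chromen-4-one
Conditions: neat melt, Ar, 240 °C (microwave 10–15 min, or bath 1–2 h with EtOH/H2O distilling out)
Reagents that add atoms: phloroglucinol, Oc1cc(O)cc(O)c1
Why: Mentzer pyrone synthesis: the β-ketoester loses EtOH to an α-oxoketene that C-acylates phloroglucinol, and the adjacent OH then cyclodehydrates onto the aryl ketone to give the flavone; aryl methyl ethers and the terminal allyl group are stable to heat, and the symmetry of phloroglucinol removes any regiochemical question.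

**Step 3**
Reactants: 5, 3-allyl-2-(2,4-dimethoxyphenyl)-5,7-dihydroxy-4H-chromen-4-one; 2, allyl bromide
Product: 6, 3-allyl-5,7-bis(allyloxy)-2-(2,4-dimethoxyphenyl)-4H-chromen-4-one
Conditions: allyl bromide (4 equiv), K2CO3 (5 equiv), DMF, 65 °C
Reagents that add atoms: allyl bromide, C=CCBr (two equivalents incorporated)
Why: Williamson ether synthesis; excess halide and heat in DMF are used to alkylate the hydrogen-bonded 5-OH as well as the 7-OH.

**Step 4**
Reactants: 6, 3-allyl-5,7-bis(allyloxy)-2-(2,4-dimethoxyphenyl)-4H-chromen-4-one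
Product: 7, 3,6,8-triallyl-2-(2,4-dimethoxyphenyl)-5,7-dihydroxy-4H-chromen-4-one
Conditions: PhNEt2, 210 °C, Ar, sealed tube, 3–6 h
Reagents that add atoms: none
Why: Double aromatic Claisen rearrangement: the 5-O-allyl can only go to C6 and the 7-O-allyl to C8; if the 7-O-allyl reaches C6 first, the 5-O-allyl is relayed to C8 by ortho-Claisen then para-Cope, so every pathway gives the 6,8-diallyl product.

**Step 5**
Reactants: 7, 3,6,8-triallyl-2-(2,4-dimethoxyphenyl)-5,7-dihydroxy-4H-chromen-4-one
Product: 8, 3,6,8-triallyl-2-(2,4-dihydroxyphenyl)-5,7-dihydroxy-4H-chromen-4-one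
Conditions: BBr3 (8 equiv), CH2Cl2, −78 → 0 °C; quench MeOH/ice at 0 °C
Reagents that add atoms: none
Why: Lewis-acid aryl methyl ether cleavage; unactivated terminal allyl groups ortho to phenols survive BBr3 at low temperature, which is why deprotection is placed before the acid-sensitive prenyl groups exist.

**Step 6**
Reactants: 8, 3,6,8-triallyl-2-(2,4-dihydroxyphenyl)-5,7-dihydroxy-4H-chromen-4-one; 9, 2-methyl-2-butene
Product: 10, artelasticin, 2-(2,4-dihydroxyphenyl)-5,7-dihydroxy-3,6,8-tris(3-methylbut-2-en-1-yl)-4H-chromen-4-one
Conditions: Grubbs II (15 mol % total, in three portions), 2-methyl-2-butene/CH2Cl2 1:1 (a little THF if needed for solubility), 40 °C, sealed tube, 12–24 h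
Reagents that add atoms: 2-methyl-2-butene, CC=C(C)C (three equivalents incorporated as =CMe2; propene lost)
Why: Ru-catalysed olefin cross-metathesis of a terminal allyl arene with excess 2-methyl-2-butene gives the trisubstituted prenyl olefin, with propene loss as driving force; free phenols and the chromone are tolerated, the three allyl groups react independently, and no stereochemistry arises.

## Compound list

1 | ethyl 3-(2,4-dimethoxyphenyl)-3-oxopropanoate | CCOC(=O)CC(=O)c1ccc(OC)cc1OC | starting material
2 | allyl bromide | C=CCBr | starting material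
3 | ethyl 2-(2,4-dimethoxybenzoyl)pent-4-enoate (racemic) | CCOC(=O)C(CC=C)C(=O)c1ccc(OC)cc1OC | intermediate
4 | phloroglucinol (benzene-1,3,5-triol) | Oc1cc(O)cc(O)c1 | starting material
5 | 3-allyl-2-(2,4-dimethoxyphenyl)-5,7-dihydroxy-4H-chromen-4-one | C=CCc1c(-c2ccc(OC)cc2OC)oc2cc(O)cc(O)c2c1=O | intermediate
6 | 3-allyl-5,7-bis(allyloxy)-2-(2,4-dimethoxyphenyl)-4H-chromen-4-one | C=CCOc1cc(OCC=C)c2c(=O)c(CC=C)c(-c3ccc(OC)cc3OC)oc2c1 | intermediate
7 | 3,6,8-triallyl-2-(2,4-dimethoxyphenyl)-5,7-dihydroxy-4H-chromen-4-one | C=CCc1c(O)c(CC=C)c2oc(-c3ccc(OC)cc3OC)c(CC=C)c(=O)c2c1O | intermediate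
8 | 3,6,8-triallyl-2-(2,4-dihydroxyphenyl)-5,7-dihydroxy-4H-chromen-4-one | C=CCc1c(O)c(CC=C)c2oc(-c3ccc(O)cc3O)c(CC=C)c(=O)c2c1O | intermediate
9 | 2-methyl-2-butene | CC=C(C)C | starting material
10 | artelasticin | CC(C)=CCc1c(O)c(CC=C(C)C)c2oc(-c3ccc(O)cc3O)c(CC=C(C)C)c(=O)c2c1O | target

## Summary

Total steps: 6. Longest linear sequence: 6 (from compound 1).

Steps most likely to fail:

1. **Step 2 (Mentzer annulation).** An α-substituted, ortho-substituted aroylacetate may react sluggishly, or give ketonic cleavage or 4-arylcoumarin (Pechmann-type) by-products. Fallback: build ring C in stages instead. Houben–Hoesch acylation of phloroglucinol with pent-4-enenitrile gives 1-(2,4,6-trihydroxyphenyl)pent-4-en-1-one; O-aroylation with 2,4-dimethoxybenzoyl chloride, Baker–Venkataraman shift and cyclodehydration then give the same compound 5.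

2. **Step 6 (triple cross-metathesis on the free tetraphenol).** Risks are poor solubility, Ru chelation by ortho-phenols, allyl-to-propenyl isomerisation, and incomplete conversion giving mixed allyl/crotyl/prenyl products. Fallback: peracetylate 8 (Ac2O/pyridine), run the metathesis on the tetraacetate, then remove the acetates with K2CO3/MeOH, which does not affect prenyl groups.

3. **Step 5 (BBr3 with three ortho-allyl phenols).** HBr addition or cyclisation to 2-methyldihydrobenzofurans is possible. Fallback: change the B-ring protection from the start. Prepare the ketoester from 2',4'-bis(methoxymethoxy)acetophenone (NaH, diethyl carbonate; then allylation) and unmask at this stage with dilute HCl/MeOH, which allyl groups tolerate.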